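The ring oxygens are traced back to one epoxide placed on an achiral, Birch-derived cyclohexa-2,5-dienol. In that six-membered carbocycle the carbinol carbon C1 (bearing C7) lies on a mirror plane through C1 and C4 and is flanked by the enantiotopic alkenes C2=C3 and C5=C6. A hydroxyl-directed asymmetric epoxidation picks one alkene: in one operation the C2–O and C3–O bonds of the oxirane form syn to the C1 hydroxyl and C1 becomes stereogenic. The oxirane is then unzipped to the cis-1,2-diol diene, whose acetonide steers singlet oxygen to the opposite face to place C3–O and C6–O. The precursor is 1-(benzoyloxymethyl)cyclohexa-2,5-dien-1-ol, already carrying the C7 benzoate of the target.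

Key step: step 6

Assumption: the facial sense of the hafnium bishydroxamate on a ring dienol cannot be carried over with confidence from acyclic tertiary allylic alcohols, so the ligand antipode, (R,R) or (S,S), that gives (1S,2S,3S)-12 is to be fixed in a pilot run with both; locants C1–C7 are those of the target in every name.

Step 1
Reactants: 1 benzoic acid
Product: 2 cyclohexa-2,5-diene-1-carboxylic acid
Conditions: Na, NH3(l), EtOH, −78 °C; NH4Cl; aq. HCl
Reagents that add atoms: none
Why: Birch reduction of the benzoate anion adds hydrogen at the ipso and para carbons because the carboxylate stabilises the intermediate anion at C1, giving the unconjugated 2,5-diene with no stereocentre.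

Step 2
Reactants: 2 cyclohexa-2,5-diene-1-carboxylic acid; 3 trimethylsilyldiazomethane
Product: 4 methyl cyclohexa-2,5-diene-1-carboxylate
Conditions: TMSCHN2, PhMe/MeOH, 0 °C → rt
Reagents that add atoms: trimethylsilyldiazomethane, C[Si](C)(C)C=[N+]=[N-]
Why: Methyl esterification with the diazoalkane runs under neutral conditions, so the skipped diene is not pushed into conjugation by base or strong acid.

Step 3
Reactants: 4 methyl cyclohexa-2,5-diene-1-carboxylate; 5 trans-3-phenyl-2-(phenylsulfonyl)oxaziridine (racemic)
Product: 7 methyl 1-hydroxycyclohexa-2,5-diene-1-carboxylate, via potassium dienolate 6 (not isolated)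
Conditions: KN(SiMe3)2, THF, −78 °C; then oxaziridine 5, −78 °C; NH4Cl
Reagents that add atoms: trans-3-phenyl-2-(phenylsulfonyl)oxaziridine, O=S(=O)(N1OC1c1ccccc1)c1ccccc1
Why: Enolate hydroxylation with an N-sulfonyloxaziridine: the cross-conjugated dienolate takes up electrophiles at C1, as in Birch reductive alkylations, and since C1 lies on the ring mirror plane no stereocentre arises.

Step 4
Reactants: 7 methyl 1-hydroxycyclohexa-2,5-diene-1-carboxylate
Product: 8 1-(hydroxymethyl)cyclohexa-2,5-dien-1-ol
Conditions: LiAlH4, THF, 0 °C; aq. NaOH work-up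
Reagents that add atoms: none
Why: Hydride reduction of the ester to the primary alcohol (LiAlH4 reduction) spares the isolated alkenes, and the basic work-up protects the acid-labile doubly allylic carbinol.

Step 5
Reactants: 8 1-(hydroxymethyl)cyclohexa-2,5-dien-1-ol; 9 benzoyl chloride
Product: 10 (1-hydroxycyclohexa-2,5-dien-1-yl)methyl benzoate
Conditions: BzCl (1.05 equiv), pyridine, CH2Cl2, −20 → 0 °C
Reagents that add atoms: benzoyl chloride, O=C(Cl)c1ccccc1
Why: Selective acylation: the unhindered primary hydroxyl reacts with the acid chloride far faster than the tertiary one, which leaves the directing C1 hydroxyl free and installs the C7 benzoate that the target keeps.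

Step 6
Reactants: 10 (1-hydroxycyclohexa-2,5-dien-1-yl)methyl benzoate; 11 cumene hydroperoxide
Product: 12 [(1S,2S,3S)-2,3-epoxy-1-hydroxycyclohex-5-en-1-yl]methyl benzoate (oxirane on the face of the C1 hydroxyl, C5=C6 intact)
Conditions: Hf(OtBu)4 (20 mol %), C2-symmetric bishydroxamic acid from trans-cyclohexane-1,2-diamine (22 mol %), cumene hydroperoxide (1.1 equiv), DMPU, 4 Å MS, PhMe, 0 °C → rt
Reagents that add atoms: cumene hydroperoxide, CC(C)(OO)c1ccccc1
Why: Alkoxide exchange places the C1 oxygen of 10 and the cumyl peroxide on tetravalent hafnium held by the chiral bishydroxamate, and the distal peroxide oxygen is then passed in one concerted step to the alkene lying under the Hf–O bond. The closest known reaction type is the hafnium or zirconium bishydroxamate epoxidation of tertiary allylic alcohols, joined to the long-used desymmetrisation of dialkenyl carbinols by directed asymmetric epoxidation. The oxirane closes by concerted oxygen-atom transfer across C2=C3, both C–O bonds forming together, so the cis ring fusion is obligatory. C2 and C3 are set by the tether (oxygen arrives on the hydroxyl face), and C1 becomes stereogenic through the ligand's choice between the enantiotopic C2=C3 and C5=C6 alkenes. The step needs enantiotopic-group selection and a stop at the mono-epoxide: the two ring alkenes are identical and equidistant from the bound oxygen, so only the ligand tells them apart, the wrongly formed enantiomer should be drained faster into the meso bis-epoxide, and the C7 benzoate keeps the primary oxygen off the metal.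

Step 7
Reactants: 12 [(1S,2S,3S)-2,3-epoxy-1-hydroxycyclohex-5-en-1-yl]methyl benzoate
Product: 15 [(1S,2S)-1,2-dihydroxycyclohexa-3,5-dien-1-yl]methyl benzoate, via hydroxy selenide 13 (not isolated), via selenoxide 14 (not isolated)
Conditions: (PhSe)2, NaBH4, EtOH, rt; then 30 % H2O2, THF, 0 °C → rt
Reagents that add atoms: none
Why: Epoxide-to-allylic-alcohol transposition by selenide opening and selenoxide syn-elimination: the soft selenolate attacks C3 (the oxirane carbon remote from quaternary C1) with inversion, and the selenoxide then leaves with the allylic C4–H instead of the carbinol C2–H, so C1 and C2 keep their configuration while C3 becomes part of the diene.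

Step 8
Reactants: 15 [(1S,2S)-1,2-dihydroxycyclohexa-3,5-dien-1-yl]methyl benzoate; 16 2,2-dimethoxypropane
Product: 17 acetonide of 15 (cis-fused 2,2-dimethyl-1,3-dioxolane on O1/O2, C3=C4–C5=C6 diene, C7 benzoate)
Conditions: Me2C(OMe)2, PPTS (cat.), CH2Cl2, rt
Reagents that add atoms: 2,2-dimethoxypropane, COC(C)(C)OC
Why: Acetonide formation by transacetalisation on the cis C1/C2 diol uses only a weak pyridinium acid, which should not ionise the dienylic C2–O bond, and touches no stereocentre.

Step 9
Reactants: 17 acetonide of 15; 18 dioxygen
Product: 20 3,6-diol acetonide (C3–OH and C6–OH cis to each other and trans to the dioxolane oxygens, C4=C5 alkene, C7 benzoate; C1, C2, C3, C6 configured as in 24), via endoperoxide 19 (not isolated)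
Conditions: O2, tetraphenylporphyrin (cat.), visible light, CH2Cl2, 0 °C; then thiourea, aq. MeOH, rt
Reagents that add atoms: dioxygen, O=O
Why: Singlet-oxygen [4+2] cycloaddition across C3 and C6 of the ring diene takes the face opposite the cis-fused dioxolane, as is general for arene cis-dihydrodiol acetonides, and thiourea then cleaves only the O–O bond, so both new C–O bonds end up cis to each other and trans to the C1/C2 oxygens.

Step 10
Reactants: 20 3,6-diol acetonide; 9 benzoyl chloride
Product: 21 tribenzoate acetonide (benzoates on O3, O6 and O7; dioxolane on O1/O2)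
Conditions: BzCl (3 equiv), pyridine, DMAP (cat.), CH2Cl2, 0 °C → rt
Reagents that add atoms: benzoyl chloride, O=C(Cl)c1ccccc1
Why: DMAP-catalysed acylation esterifies both secondary allylic alcohols without touching their configuration, and any earlier benzoyl shift among O3, O6 and O7 is levelled here because all three end up benzoylated.

Step 11
Reactants: 21 tribenzoate acetonide
Product: 22 desacetyl target (free cis C1/C2 diol; benzoates on O3, O6 and O7; configuration as in 24)
Conditions: CF3CO2H/H2O (9:1), CH2Cl2, 0 °C → rt
Reagents that add atoms: none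
Why: Acid-catalysed acetal hydrolysis frees the C1/C2 diol, while the benzoates, including the allylic ones whose ionisation is slowed by the neighbouring oxygens, should survive brief aqueous acid.

Step 12
Reactants: 22 desacetyl target; 23 acetic anhydride
Product: 24 [(1R,2S,3R,6S)-2-acetoxy-3,6-bis(benzoyloxy)-1-hydroxycyclohex-4-en-1-yl]methyl benzoate
Conditions: Ac2O (1.5 equiv), pyridine, DMAP (cat.), CH2Cl2, 0 °C
Reagents that add atoms: acetic anhydride, CC(=O)OC(C)=O
Why: Selective acetylation: the secondary C2 hydroxyl is esterified while the tertiary C1 hydroxyl, flanked by three substituted carbons, should stay free under these mild conditions, and no stereocentre is involved.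

Compound list
1 | benzoic acid | O=C(O)c1ccccc1 | starting material
2 | cyclohexa-2,5-diene-1-carboxylic acid | OC(=O)C1C=CCC=C1 | intermediate
3 | trimethylsilyldiazomethane | C[Si](C)(C)C=[N+]=[N-] | starting material
4 | methyl cyclohexa-2,5-diene-1-carboxylate | COC(=O)C1C=CCC=C1 | intermediate
5 | trans-3-phenyl-2-(phenylsulfonyl)oxaziridine (racemic) | O=S(=O)(N1OC1c1ccccc1)c1ccccc1 | starting material
6 | potassium dienolate of 4 (not isolated) | [K+].COC([O-])=C1C=CCC=C1 | intermediate
7 | methyl 1-hydroxycyclohexa-2,5-diene-1-carboxylate | COC(=O)C1(O)C=CCC=C1 | intermediate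
8 | 1-(hydroxymethyl)cyclohexa-2,5-dien-1-ol | OCC1(O)C=CCC=C1 | intermediate
9 | benzoyl chloride | O=C(Cl)c1ccccc1 | starting material
10 | (1-hydroxycyclohexa-2,5-dien-1-yl)methyl benzoate | OC1(COC(=O)c2ccccc2)C=CCC=C1 | intermediate
11 | cumene hydroperoxide | CC(C)(OO)c1ccccc1 | starting material
12 | [(1S,2S,3S)-2,3-epoxy-1-hydroxycyclohex-5-en-1-yl]methyl benzoate (oxirane cis to the C1 hydroxyl) | O[C@]1(COC(=O)c2ccccc2)C=CC[C@@H]2O[C@H]12 | intermediate
13 | hydroxy selenide (not isolated): C1/C2 cis-diol, C3 phenylselanyl trans to the C2 hydroxyl, C5=C6 alkene, C7 benzoate | O[C@H]1[C@H]([Se]c2ccccc2)CC=C[C@]1(O)COC(=O)c1ccccc1 | intermediate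
14 | selenoxide of 13 (not isolated; both configurations at selenium) | O[C@H]1[C@H]([Se](=O)c2ccccc2)CC=C[C@]1(O)COC(=O)c1ccccc1 | intermediate
15 | [(1S,2S)-1,2-dihydroxycyclohexa-3,5-dien-1-yl]methyl benzoate (cis-diol) | O[C@H]1C=CC=C[C@]1(O)COC(=O)c1ccccc1 | intermediate
16 | 2,2-dimethoxypropane | COC(C)(C)OC | starting material
17 | acetonide of 15 (cis-fused dioxolane on O1/O2, 3,5-diene) | CC1(C)O[C@H]2C=CC=C[C@@]2(COC(=O)c3ccccc3)O1 | intermediate
18 | dioxygen | O=O | starting material
19 | endoperoxide (not isolated): O–O bridge from C3 to C6 on the face opposite the dioxolane, C4=C5 alkene | CC1(C)O[C@H]2[C@H]3C=C[C@H](OO3)[C@@]2(COC(=O)c4ccccc4)O1 | intermediate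
20 | 3,6-diol acetonide (C3–OH and C6–OH trans to the dioxolane oxygens, C4=C5 alkene, C7 benzoate) | CC1(C)O[C@H]2[C@H](O)C=C[C@H](O)[C@@]2(COC(=O)c3ccccc3)O1 | intermediate
21 | tribenzoate acetonide (3,6-di-O-benzoate of 20) | CC1(C)O[C@H]2[C@H](OC(=O)c3ccccc3)C=C[C@H](OC(=O)c3ccccc3)[C@@]2(COC(=O)c3ccccc3)O1 | intermediate
22 | desacetyl target (free C1/C2 cis-diol, benzoates on O3, O6, O7) | O[C@H]1[C@H](OC(=O)c2ccccc2)C=C[C@H](OC(=O)c2ccccc2)[C@]1(O)COC(=O)c1ccccc1 | intermediate
23 | acetic anhydride | CC(=O)OC(C)=O | starting material
24 | [(1R,2S,3R,6S)-2-acetoxy-3,6-bis(benzoyloxy)-1-hydroxycyclohex-4-en-1-yl]methyl benzoate | CC(=O)O[C@H]1[C@H](OC(=O)c2ccccc2)C=C[C@H](OC(=O)c2ccccc2)[C@]1(O)COC(=O)c1ccccc1 | target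

Total step count: 12. Longest linear sequence: 12 steps (1 → 24).

Steps most likely to fail

1. Step 6. The doubly allylic tertiary alkoxide may ionise at the Lewis-acidic metal and aromatise by loss of water. The ligand may also discriminate poorly between the two enantiotopic ring alkenes, or oxidation may run on to the meso bis-epoxide. Fallback: setting out from 10, hydroxyl-directed epoxidation with VO(acac)2 and tBuOOH in CH2Cl2 should give the racemic syn-epoxide F1. The selenium sequence of step 7 would carry it through the racemic hydroxy selenide F2 and the racemic selenoxide F3 to the racemic dienediol F4. A lipase (Burkholderia cepacia lipase, vinyl acetate, tBuOMe) is then expected, by the usual size rule for secondary alcohols, to acetylate only the (2R)-antipode, giving the ent-15 2-acetate F5 and leaving (1S,2S)-15. After chromatography the fallback comes back to the route at 15.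

2. Step 7. Selenolate attack may be slow or leak to C2. The peroxide and seleninic acid mixture may epoxidise the electron-rich diene, or the free dienediol may dimerise by [4+2] addition on concentration. Fallback: setting out from 12, Li2NiBr4 in THF should open the oxirane at C3 to the trans-bromohydrin F6. 2,2-Dimethoxypropane with PPTS would then give the bromo acetonide F7. DBU in PhMe at 80 °C should effect anti E2 loss of HBr through the allylic C4–H (the C2–H is syn to bromine and cannot take part), giving 17. The route is rejoined at 17 and 15 is bypassed.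

3. Step 3. The oxaziridine may attack C3 of the dienolate instead of C1, the new alkoxide may add to the sulfonimine by-product, or the hydroxy ester may aromatise while it sits as its alkoxide in base. Fallback: setting out from 4, the same potassium dienolate 6 is quenched with dibenzoyl peroxide (enolate acyloxylation) to give methyl 1-(benzoyloxy)cyclohexa-2,5-diene-1-carboxylate F8, in which the oxygen arrives already capped. LiAlH4 then reduces both esters to diol 8, where the route is rejoined, 7 being bypassed.

Further compounds
F1 | step 6 | racemic syn-epoxide (12 and its mirror image) | O[C@]1(COC(=O)c2ccccc2)C=CC[C@@H]2O[C@H]12.O[C@@]1(COC(=O)c2ccccc2)C=CC[C@H]2O[C@@H]12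
F2 | step 6 | racemic hydroxy selenide (13 and its mirror image) | O[C@H]1[C@H]([Se]c2ccccc2)CC=C[C@]1(O)COC(=O)c1ccccc1.O[C@@H]1[C@@H]([Se]c2ccccc2)CC=C[C@@]1(O)COC(=O)c1ccccc1
F3 | step 6 | racemic selenoxide (14 and its mirror image) | O[C@H]1[C@H]([Se](=O)c2ccccc2)CC=C[C@]1(O)COC(=O)c1ccccc1.O[C@@H]1[C@@H]([Se](=O)c2ccccc2)CC=C[C@@]1(O)COC(=O)c1ccccc1
F4 | step 6 | racemic dienediol (15 and its mirror image) | O[C@H]1C=CC=C[C@]1(O)COC(=O)c1ccccc1.O[C@@H]1C=CC=C[C@@]1(O)COC(=O)c1ccccc1
F5 | step 6 | ent-15 2-acetate, [(1R,2R)-2-acetoxy-1-hydroxycyclohexa-3,5-dien-1-yl]methyl benzoate | CC(=O)O[C@@H]1C=CC=C[C@@]1(O)COC(=O)c1ccccc1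
F6 | step 7 | trans-bromohydrin (C3 bromide trans to the C2 hydroxyl, C1/C2 cis-diol, C5=C6 alkene) | O[C@H]1[C@H](Br)CC=C[C@]1(O)COC(=O)c1ccccc1
F7 | step 7 | bromo acetonide (dioxolane on O1/O2 of F6) | CC1(C)O[C@H]2[C@H](Br)CC=C[C@@]2(COC(=O)c3ccccc3)O1
F8 | step 3 | methyl 1-(benzoyloxy)cyclohexa-2,5-diene-1-carboxylate | COC(=O)C1(OC(=O)c2ccccc2)C=CCC=C1
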